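## Retrosynthetic overview

- The plan rests on ring B. C1' (CO2H), C2' (free OH), C3'-H, C4' (O-acyl of ring A), C5'-H and C6' (propyl) form a resorcinol monoester. A 3-acyloxy-1,4-enyne and one CO build this pattern, so no phenol differentiation is needed.
- Ring B is cut at O-C4', C2'-C3' and C1'-C2'. This leads to CO and the ring A ester of benzyl (E)-4-hydroxy-3-propylhex-2-en-5-ynoate.
- The enynol comes from benzyl glyoxylate (ozonolysis of dibenzyl fumarate), pentanal (crossed aldol condensation) and ethynylmagnesium bromide.
- Ring A is bought as methyl orsellinate. It is taken on by 4-O-methylation, 2-O-benzylation, lateral acylation, ketalisation and saponification, then joined to the enynol by Mitsunobu esterification.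
- Ring order: ring A is preformed and ring B is closed last. Ketal hydrolysis and a final neutral hydrogenolysis release the target.

Key step: step 10

Remark: the target has no stereocentre. Only the E geometry of the enoate needs control, and the carbinol carbon of the enynol is carried racemic because it ends as an sp2 carbon of ring B.

## Route

Step 1
Reactants: 1 methyl orsellinate (methyl 2,4-dihydroxy-6-methylbenzoate)
Product: 2 methyl 2-hydroxy-4-methoxy-6-methylbenzoate
Conditions: MeI (1.05 equiv), K2CO3 (1.1 equiv), acetone, reflux
Reagents that add atoms: iodomethane, CI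
Why: Williamson O-methylation should take the C4 hydroxyl only, because the C2 hydroxyl is hydrogen-bonded to the ester carbonyl and is the poorer nucleophile.

Step 2
Reactants: 2 methyl 2-hydroxy-4-methoxy-6-methylbenzoate
Product: 3 methyl 2-(benzyloxy)-4-methoxy-6-methylbenzoate
Conditions: BnBr, K2CO3, DMF, 60 °C
Reagents that add atoms: benzyl bromide, BrCc1ccccc1
Why: Williamson etherification in a dipolar aprotic solvent overcomes the chelation and masks the phenol, which would otherwise consume base in step 3, compete as pronucleophile in step 9 and trap the ketene in step 10.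

Step 3
Reactants: 3 methyl 2-(benzyloxy)-4-methoxy-6-methylbenzoate; 4 N-methoxy-N-methylbutanamide
Product: 7 methyl 2-(benzyloxy)-4-methoxy-6-(2-oxopentyl)benzoate, via benzylic lithium species 5 (not isolated), via lithium hemiaminal adduct 6 (not isolated)
Conditions: LiN(i-Pr)2 (1.2 equiv), THF, −78 °C; then 4, −78 °C; AcOH quench at −78 °C
Reagents that add atoms: none
Why: This is lateral lithiation of an ortho-toluate followed by Weinreb ketone synthesis, in which the ester acidifies the ortho methyl group and the chelated adduct 6 lasts until the quench, so the ketone can neither be attacked again nor protonate 5.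

Step 4
Reactants: 7 methyl 2-(benzyloxy)-4-methoxy-6-(2-oxopentyl)benzoate
Product: 8 methyl 2-(benzyloxy)-4-methoxy-6-[(2-propyl-1,3-dioxolan-2-yl)methyl]benzoate
Conditions: (Me3SiOCH2)2, Me3SiOTf (5 mol %), CH2Cl2, −78 → −20 °C; pyridine quench
Reagents that add atoms: 1,2-bis(trimethylsilyloxy)ethane, C[Si](C)(C)OCCO[Si](C)(C)C
Why: Noyori ketalisation runs aprotic and cold and is driven by formation of the strong Si-O-Si bond, which avoids the hot protic acid that would close the keto ester to an isocoumarin.

Step 5
Reactants: 8 methyl 2-(benzyloxy)-4-methoxy-6-[(2-propyl-1,3-dioxolan-2-yl)methyl]benzoate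
Product: 10 2-(benzyloxy)-4-methoxy-6-[(2-propyl-1,3-dioxolan-2-yl)methyl]benzoic acid, via potassium carboxylate 9 (not isolated)
Conditions: KOH, DMSO-H2O, 90 °C; then cold 1 M HCl to pH 4, 0 °C, immediate extraction into EtOAc
Reagents that add atoms: potassium hydroxide, [K+].[OH-]
Why: In this saponification the poorly solvated hydroxide of aqueous DMSO overcomes the di-ortho hindrance, the ketal and both ethers are inert to base, and the brief cold acidification spares the ketal.

Step 6
Reactants: 11 dibenzyl fumarate
Product: 13 benzyl glyoxylate (benzyl 2-oxoacetate), via secondary ozonide 12 (not isolated)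
Conditions: O3, CH2Cl2, −78 °C; then Me2S, −78 °C → rt
Reagents that add atoms: ozone, [O-][O+]=O
Why: Ozonolysis with reductive work-up cleaves the symmetrical alkene into two molecules of the same aldehyde, and the alkene reacts much faster than the benzyl rings.

Step 7
Reactants: 13 benzyl glyoxylate; 14 pentanal
Product: 16 benzyl (E)-3-formylhex-2-enoate, via aldol adduct 15 (not isolated)
Conditions: Bu2NH (20 mol %), AcOH (20 mol %), toluene, 80 °C, slow addition of 14
Reagents that add atoms: none
Why: In this amine-catalysed crossed aldol condensation the enamine of pentanal attacks the non-enolisable and far more electrophilic glyoxylate aldehyde, 15 loses water by E1cB, and reversible amine addition should equilibrate the alkene to the E isomer with CHO and CO2Bn trans.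

Step 8
Reactants: 16 benzyl (E)-3-formylhex-2-enoate; 17 ethynylmagnesium bromide
Product: 19 benzyl (E)-4-hydroxy-3-propylhex-2-en-5-ynoate (racemic), via bromomagnesium alkoxide 18 (not isolated)
Conditions: 17 (1.1 equiv, 0.5 M in THF), THF, −78 °C; sat. aq. NH4Cl
Reagents that add atoms: none
Why: Grignard 1,2-addition picks the aldehyde as the most electrophilic carbonyl, alkynyl Grignard reagents do not add in a conjugate sense, the E geometry keeps the alkoxide away from the ester so no butenolide forms, and the new stereocentre is formed racemic and erased in step 10.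

Step 9
Reactants: 10 2-(benzyloxy)-4-methoxy-6-[(2-propyl-1,3-dioxolan-2-yl)methyl]benzoic acid; 19 benzyl (E)-4-hydroxy-3-propylhex-2-en-5-ynoate
Product: 20 benzyl (E)-4-{2-(benzyloxy)-4-methoxy-6-[(2-propyl-1,3-dioxolan-2-yl)methyl]benzoyloxy}-3-propylhex-2-en-5-ynoate (racemic)
Conditions: PPh3, DIAD, toluene, 0 °C → rt
Reagents that add atoms: none
Why: Mitsunobu esterification activates the alcohol and uses the carboxylate only as an oxygen nucleophile, so the crowded acyl carbon is never attacked, the ketal never faces an activated acyl group, no amine base touches the acidic C4-H, and inversion at the racemic carbinol has no consequence.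

Step 10
Reactants: 20 benzyl (E)-4-{2-(benzyloxy)-4-methoxy-6-[(2-propyl-1,3-dioxolan-2-yl)methyl]benzoyloxy}-3-propylhex-2-en-5-ynoate; 21 carbon monoxide
Product: 24 benzyl 4-{2-(benzyloxy)-4-methoxy-6-[(2-propyl-1,3-dioxolan-2-yl)methyl]benzoyloxy}-2-hydroxy-6-propylbenzoate, via dienylketene 22 (not isolated), via cyclohexadienone 23 (not isolated)
Conditions: [RhCl(CO)2]2 (5 mol %), CO (50-80 atm, autoclave), dry CH2Cl2, 80 °C
Reagents that add atoms: none
Why: This is the rhodium-catalysed carbonylative [5+1] benzannulation of 3-acyloxy-1,4-enynes, a known entry to resorcinol monoesters, used here with an aroyl migrating group and an ester on the alkene terminus, which stretches the usual scope. Monovalent rhodium binds the terminal alkyne of 20, the ester carbonyl oxygen adds 5-exo to the internal alkyne carbon, and opening of the resulting 1,3-dioxolenium ion carries the ring A acyloxy group onto that carbon (new O-C4' bond) while a rhodium vinylcarbene is left on the former terminal carbon (C3'). Insertion of CO 21 into the carbene makes the C2'-C3' bond and releases dienylketene 22, whose thermal disrotatory six-electron electrocyclisation joins the ketene carbon to the ester-bearing alkene carbon (C1'-C2' bond) and closes the six-membered ring B as cyclohexadienone 23. Enolisation of the β-keto ester unit of 23 is driven by aromatisation and by the hydrogen bond to the benzyl ester and gives the C2' phenol; no stereocentre is created, and the racemic carbinol carbon of 20 becomes the planar C5'-H. The 1,2-shift has to win over the 1,3-shift to an allenyl ester and over a Rautenstrauch-type five-ring closure: the unsubstituted alkyne terminus steers the oxygen to the internal carbon, the electron-poor enoate is a poor partner for the cationic five-ring closure, and CO pressure intercepts the carbene. The E geometry puts H inward and CO2Bn outward at the closing terminus, and because only the remote carbonyl oxygen of the aroyl group takes part (bulky pivalates migrate well in this reaction class), the two ortho substituents of ring A should not block the shift.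

Step 11
Reactants: 24 benzyl 4-{2-(benzyloxy)-4-methoxy-6-[(2-propyl-1,3-dioxolan-2-yl)methyl]benzoyloxy}-2-hydroxy-6-propylbenzoate
Product: 25 benzyl 4-{[2-(benzyloxy)-4-methoxy-6-(2-oxopentyl)benzoyl]oxy}-2-hydroxy-6-propylbenzoate
Conditions: 1 M aq. HCl, THF, rt
Reagents that add atoms: water, O
Why: Acid-catalysed hydrolysis of a dialkyl ketone dioxolane is fast at room temperature, the di-ortho-substituted depside ester and the benzyl ester resist dilute acid, and doing this before debenzylation keeps acid away from the decarboxylation-prone free salicylic acid.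

Step 12
Reactants: 25 benzyl 4-{[2-(benzyloxy)-4-methoxy-6-(2-oxopentyl)benzoyl]oxy}-2-hydroxy-6-propylbenzoate
Product: 26 2-hydroxy-4-{[2-hydroxy-4-methoxy-6-(2-oxopentyl)benzoyl]oxy}-6-propylbenzoic acid (CNP0187582.0)
Conditions: H2 (1 atm), 10% Pd/C, EtOAc, rt
Reagents that add atoms: none
Why: Catalytic hydrogenolysis removes the benzyl ether and the benzyl ester together under neutral conditions that leave the non-conjugated ketone, the depside ester and the aryl methyl ether untouched.

## Compound list

1 | methyl orsellinate (methyl 2,4-dihydroxy-6-methylbenzoate) | COC(=O)c1c(C)cc(O)cc1O | starting material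
2 | methyl 2-hydroxy-4-methoxy-6-methylbenzoate | COC(=O)c1c(C)cc(OC)cc1O | intermediate
3 | methyl 2-(benzyloxy)-4-methoxy-6-methylbenzoate | COC(=O)c1c(C)cc(OC)cc1OCc1ccccc1 | intermediate
4 | N-methoxy-N-methylbutanamide | CCCC(=O)N(C)OC | starting material
5 | benzylic lithium species of 3 (in situ) | [Li]Cc1cc(OC)cc(OCc2ccccc2)c1C(=O)OC | intermediate
6 | lithium hemiaminal adduct of 5 and 4 (in situ) | CCCC(O[Li])(Cc1cc(OC)cc(OCc2ccccc2)c1C(=O)OC)N(C)OC | intermediate
7 | methyl 2-(benzyloxy)-4-methoxy-6-(2-oxopentyl)benzoate | CCCC(=O)Cc1cc(OC)cc(OCc2ccccc2)c1C(=O)OC | intermediate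
8 | methyl 2-(benzyloxy)-4-methoxy-6-[(2-propyl-1,3-dioxolan-2-yl)methyl]benzoate | CCCC1(Cc2cc(OC)cc(OCc3ccccc3)c2C(=O)OC)OCCO1 | intermediate
9 | potassium 2-(benzyloxy)-4-methoxy-6-[(2-propyl-1,3-dioxolan-2-yl)methyl]benzoate (in situ) | CCCC1(Cc2cc(OC)cc(OCc3ccccc3)c2C(=O)[O-])OCCO1.[K+] | intermediate
10 | 2-(benzyloxy)-4-methoxy-6-[(2-propyl-1,3-dioxolan-2-yl)methyl]benzoic acid | CCCC1(Cc2cc(OC)cc(OCc3ccccc3)c2C(=O)O)OCCO1 | intermediate
11 | dibenzyl fumarate | O=C(/C=C/C(=O)OCc1ccccc1)OCc1ccccc1 | starting material
12 | dibenzyl 1,2,4-trioxolane-3,5-dicarboxylate, secondary ozonide (in situ) | O=C(OCc1ccccc1)C1OOC(O1)C(=O)OCc1ccccc1 | intermediate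
13 | benzyl glyoxylate (benzyl 2-oxoacetate) | O=CC(=O)OCc1ccccc1 | intermediate
14 | pentanal | CCCCC=O | starting material
15 | benzyl 3-formyl-2-hydroxyhexanoate, aldol adduct, diastereomer mixture (in situ) | CCCC(C=O)C(O)C(=O)OCc1ccccc1 | intermediate
16 | benzyl (E)-3-formylhex-2-enoate | O=C/C(CCC)=C/C(=O)OCc1ccccc1 | intermediate
17 | ethynylmagnesium bromide | C#C[Mg]Br | starting material
18 | bromomagnesium alkoxide of 19 (in situ, racemic) | C#CC(O[Mg]Br)/C(CCC)=C/C(=O)OCc1ccccc1 | intermediate
19 | benzyl (E)-4-hydroxy-3-propylhex-2-en-5-ynoate (racemic) | C#CC(O)/C(CCC)=C/C(=O)OCc1ccccc1 | intermediate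
20 | benzyl (E)-4-{2-(benzyloxy)-4-methoxy-6-[(2-propyl-1,3-dioxolan-2-yl)methyl]benzoyloxy}-3-propylhex-2-en-5-ynoate (racemic) | C#CC(OC(=O)c1c(OCc2ccccc2)cc(OC)cc1CC1(CCC)OCCO1)/C(CCC)=C/C(=O)OCc1ccccc1 | intermediate
21 | carbon monoxide | [C-]#[O+] | starting material
22 | benzyl (2E,4E)-5-(aroyloxy)-7-oxo-3-propylhepta-2,4,6-trienoate, dienylketene with aroyl = ring A acyl of 10 (in situ) | O=C=C/C(OC(=O)c1c(OCc2ccccc2)cc(OC)cc1CC1(CCC)OCCO1)=C\C(CCC)=C\C(=O)OCc1ccccc1 | intermediate
23 | benzyl 4-(aroyloxy)-2-oxo-6-propylcyclohexa-3,5-diene-1-carboxylate, aroyl = ring A acyl of 10 (in situ, racemic) | O=C1C=C(OC(=O)c2c(OCc3ccccc3)cc(OC)cc2CC2(CCC)OCCO2)C=C(CCC)C1C(=O)OCc1ccccc1 | intermediate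
24 | benzyl 4-{2-(benzyloxy)-4-methoxy-6-[(2-propyl-1,3-dioxolan-2-yl)methyl]benzoyloxy}-2-hydroxy-6-propylbenzoate | CCCC1(Cc2cc(OC)cc(OCc3ccccc3)c2C(=O)Oc2cc(O)c(C(=O)OCc3ccccc3)c(CCC)c2)OCCO1 | intermediate
25 | benzyl 4-{[2-(benzyloxy)-4-methoxy-6-(2-oxopentyl)benzoyl]oxy}-2-hydroxy-6-propylbenzoate | CCCC(=O)Cc1cc(OC)cc(OCc2ccccc2)c1C(=O)Oc1cc(O)c(C(=O)OCc2ccccc2)c(CCC)c1 | intermediate
26 | 2-hydroxy-4-{[2-hydroxy-4-methoxy-6-(2-oxopentyl)benzoyl]oxy}-6-propylbenzoic acid (CNP0187582.0) | CCCC(=O)Cc1cc(OC)cc(O)c1C(=O)Oc1cc(O)c(C(=O)O)c(CCC)c1 | target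

## Step count and risks

Total step count: 12.
Longest linear sequence: 9 (steps 1-5 and 9-12).

**Step 10, carbonylative benzannulation.**
- What may go wrong: the acyloxy shift may be sluggish on the electron-poor enyne. The 1,3-shift, five-ring closure or alkyne oligomerisation may compete. The ketene may be intercepted by adventitious nucleophiles before it closes.
- Fallback: it sets out from acid 10 and comes back at depside 24, building the depside bond by classical acylation of a preformed ring B. Commercial 2,4-dihydroxy-6-propylbenzoic acid is alkylated on its carboxylate (BnBr, KHCO3, DMF, rt) to benzyl 2,4-dihydroxy-6-propylbenzoate F1. Acid 10 is then coupled to F1 by Steglich esterification (DCC, cat. DMAP, CH2Cl2, 0 °C → rt). The C2' hydroxyl is hydrogen-bonded to the benzyl ester, so acylation should fall on the C4' hydroxyl and give 24. Steps 11 and 12 follow unchanged.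

**Step 9, Mitsunobu esterification.**
- What may go wrong: substitution at the crowded carbinol may be slow. Attack may be diverted to the alkyne terminus in an SN2' sense. Propargyl-to-allenyl isomerisation of the acidic C4-H system or acylation of the hydrazide may consume material.
- Fallback: it sets out from acid 10 and from alkoxide 18 (made from 16 and 17 as in step 8) and comes back at ester 20. The polarity of the bond formation is reversed. Acid 10 is converted with cyanuric fluoride and pyridine in CH2Cl2 into 2-(benzyloxy)-4-methoxy-6-[(2-propyl-1,3-dioxolan-2-yl)methyl]benzoyl fluoride F2, a small and non-ionising acyl donor. The solution of 18 at −78 °C is not quenched but treated with F2 (cat. DMAP if needed) and warmed to 0 °C, so the alkoxide is acylated directly to 20 without added base.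

**Step 7, crossed aldol condensation.**
- What may go wrong: pentanal may self-condense and the glyoxylate may oligomerise. The alkene may not equilibrate fully to the E isomer. The amine may be lost by conjugate addition to the enal.
- Fallback: it sets out from glyoxylate 13 and comes back at enal 16, replacing the aldol by a Wittig olefination. Butyltriphenylphosphonium bromide and KOt-Bu in THF give butylidene(triphenyl)-λ5-phosphane F3. Formylation of F3 with methyl formate gives the stabilised ylide 2-(triphenyl-λ5-phosphanylidene)pentanal F4. F4 and 13 in CH2Cl2 at rt should give 16, because formyl-stabilised ylides place the aldehyde residue (here CO2Bn) trans to CHO.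

## Further compounds

F1 | step 10 | benzyl 2,4-dihydroxy-6-propylbenzoate | CCCc1cc(O)cc(O)c1C(=O)OCc1ccccc1
F2 | step 9 | 2-(benzyloxy)-4-methoxy-6-[(2-propyl-1,3-dioxolan-2-yl)methyl]benzoyl fluoride | CCCC1(Cc2cc(OC)cc(OCc3ccccc3)c2C(=O)F)OCCO1
F3 | step 7 | butylidene(triphenyl)-λ5-phosphane | CCCC=P(c1ccccc1)(c1ccccc1)c1ccccc1
F4 | step 7 | 2-(triphenyl-λ5-phosphanylidene)pentanal | CCCC(C=O)=P(c1ccccc1)(c1ccccc1)c1ccccc1
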